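**Plan**

1. Retrosynthesis: the two oxiranes (C1–C10, C4–C5) come off first, then the C13 acetate and the C8 ester. This leaves allylic alcohol 18, an (E,E)-germacra-1(10),4-diene fused to a butenolide.
2. Central cut, C7–C8: C8 is a carbinol carbon of the ten-membered ring and sits on C7, the β-carbon of the butenolide ring (C8(OH)–C7=C11–C12=O). The ring therefore opens to a C8 aldehyde and a C7 iodide, and the normally electrophilic β-carbon is made nucleophilic as an alkenylchromium: two acceptor carbons joined by polarity reversal.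
3. The iodobutenolide is cut at O–C6 and C7–I (iodolactonisation of an allenoate C11=C7=C6), the allenoate at C11–C12 (carbonylation of a propargylic carbonate), and the propargylic alcohol at C6–C7 (alkynylation of a geranyl-derived enal).
4. Forward order: one-carbon-extended chain from geranyl acetate, alkynylation, butenolide ring, ten-membered carbocycle, C8 ester, C13 acetate, both oxiranes last.
5. Stereochemistry: C6 from ligand-controlled alkynylation, relayed centre to axis to centre. C8 from the chelation-controlled ring closure. The side-chain carbinol from a chiral-pool acid. C1, C10, C4 and C5 from peripheral peracid attack on the crown conformer.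

Key step: step 12

Remark: germacrane numbering is used throughout (ring C1–C10, lactone carbons C11–C13 with the ring oxygen on C6, C14 on C10, C15 on C4). The target is read as the 1β,10α:4α,5β-diepoxide with 6α- and 8α-oxygens and both methyl groups β.
Assumption: (R,R)-ProPhenol is taken to deliver the alkynylzinc to the Re face of enal 8, by analogy with its usual sense of induction. If the sense is opposite for this enal, the antipodal ligand is used.
Assumption: ether 9 and bromo acid 19 are treated as purchasable.

**Step 1**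
Reactants: 1 geranyl acetate
Product: 3 (2E,6E)-3,7-dimethyl-8-oxoocta-2,6-dien-1-yl acetate, via allylic alcohol 2 (not isolated)
Conditions: SeO2 (cat.), t-BuOOH, salicylic acid (cat.), CH2Cl2, rt; crude mixture then MnO2, CH2Cl2, rt
Reagents that add atoms: tert-butyl hydroperoxide, CC(C)(C)OO
Why: Riley allylic oxidation (ene reaction then [2,3] shift) selectively oxidises the E-methyl group of the terminal trisubstituted alkene, and MnO2 should bring the alcohol/aldehyde mixture to the enal without touching the acetate.

**Step 2**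
Reactants: 3 (2E,6E)-3,7-dimethyl-8-oxoocta-2,6-dien-1-yl acetate
Product: 4 (2E,6E)-3,7-dimethylnona-2,6,8-trien-1-yl acetate
Conditions: Ph3PCH3Br, n-BuLi, THF, −78 → 0 °C (about one equivalent of ylide)
Reagents that add atoms: methyltriphenylphosphonium bromide, C[P+](c1ccccc1)(c1ccccc1)c1ccccc1.[Br-]
Why: Wittig methylenation; the aldehyde should react far faster than the acetate at low temperature, and the trisubstituted E-alkene is not touched.

**Step 3**
Reactants: 4 (2E,6E)-3,7-dimethylnona-2,6,8-trien-1-yl acetate
Product: 6 (2E,6E)-3,7-dimethylnona-2,6-diene-1,9-diol, via alkyl-9-BBN adduct 5 (not isolated)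
Conditions: 9-BBN, THF, 0 °C → rt; then 3 M NaOH, 30% H2O2, 0 → 50 °C
Reagents that add atoms: hydrogen peroxide, OO
Why: Brown hydroboration–oxidation; the bulky borane should add only to the monosubstituted terminus of the diene (anti-Markovnikov, as in homogeraniol-type preparations), and the alkaline peroxide oxidises the C–B bond and saponifies the acetate in the same operation.

**Step 4**
Reactants: 6 (2E,6E)-3,7-dimethylnona-2,6-diene-1,9-diol
Product: 7 (2E,6E)-9-hydroxy-3,7-dimethylnona-2,6-dienal
Conditions: activated MnO2, CH2Cl2, rt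
Reagents that add atoms: none
Why: MnO2 oxidises allylic alcohols only, so the C6 alcohol should give the E-enal while the homoallylic C8 alcohol stays.

**Step 5**
Reactants: 7 (2E,6E)-9-hydroxy-3,7-dimethylnona-2,6-dienal
Product: 8 (2E,6E)-9-[(tert-butyldimethylsilyl)oxy]-3,7-dimethylnona-2,6-dienal
Conditions: TBSCl, imidazole, CH2Cl2, 0 °C
Reagents that add atoms: tert-butyldimethylsilyl chloride, CC(C)(C)[Si](C)(C)Cl
Why: Routine silylation of the primary alcohol masks the future C8 aldehyde as an ether that fluoride removes later.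

**Step 6**
Reactants: 8 (2E,6E)-9-[(tert-butyldimethylsilyl)oxy]-3,7-dimethylnona-2,6-dienal; 9 4-methoxybenzyl propargyl ether
Product: 11 (4S,5E,9E)-12-[(tert-butyldimethylsilyl)oxy]-1-[(4-methoxybenzyl)oxy]-6,10-dimethyldodeca-5,9-dien-2-yn-4-ol, via alkynyl(methyl)zinc 10 (not isolated)
Conditions: Me2Zn, (R,R)-ProPhenol (cat.), Ph3PO (cat.), toluene, 0 °C; slow addition of 8; aq. NH4Cl work-up
Reagents that add atoms: none
Why: Zn-ProPhenol asymmetric alkynylation; the dinuclear zinc complex should bind the enal and alkynylzinc 10 and deliver the alkyne to the Re face in a 1,2-addition, setting the C6 carbinol as S, which is opposite in space to the lactone centre because steps 8 and 9 together invert it.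

**Step 7**
Reactants: 11 (4S,5E,9E)-12-[(tert-butyldimethylsilyl)oxy]-1-[(4-methoxybenzyl)oxy]-6,10-dimethyldodeca-5,9-dien-2-yn-4-ol
Product: 12 (4S,5E,9E)-12-[(tert-butyldimethylsilyl)oxy]-1-[(4-methoxybenzyl)oxy]-6,10-dimethyldodeca-5,9-dien-2-yn-4-yl methyl carbonate
Conditions: ClCO2Me, pyridine, DMAP (cat.), CH2Cl2, 0 °C
Reagents that add atoms: methyl chloroformate, COC(=O)Cl
Why: O-Acylation to the carbonate gives a leaving group that ionises under neutral conditions and carries its own methoxide; the stereocentre is not touched.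

**Step 8**
Reactants: 12 the propargylic methyl carbonate
Product: 13 methyl (Ra,5E,9E)-12-[(tert-butyldimethylsilyl)oxy]-2-{[(4-methoxybenzyl)oxy]methyl}-6,10-dimethyldodeca-2,3,5,9-tetraenoate
Conditions: Pd2(dba)3·CHCl3 (cat.), PPh3, CO (5 atm), MeOH/THF, rt
Reagents that add atoms: carbon monoxide, [C-]#[O+]
Why: Palladium-catalysed decarboxylative carbonylation of a propargylic carbonate; zerovalent palladium should displace the carbonate in an anti SN2' sense at C11, CO inserts into the σ-allenyl–Pd bond with retention and the released methoxide captures the acyl complex, so the C6 centre is transferred to the Ra allene axis.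

**Step 9**
Reactants: 13 the allenoate
Product: 14 (5R)-5-[(1E,5E)-8-[(tert-butyldimethylsilyl)oxy]-2,6-dimethylocta-1,5-dien-1-yl]-4-iodo-3-{[(4-methoxybenzyl)oxy]methyl}furan-2(5H)-one
Conditions: I2, NaHCO3, MeCN/H2O (15:1), 0 °C → rt, dark
Reagents that add atoms: iodine, II
Why: Iodolactonisation of a 2,3-allenoate; iodine should add to the central carbon C7 on the C13 side and the ester carbonyl oxygen closes on C6 from the opposite side with loss of methanol, so the axis is transferred back to the C6 centre (R here) and the C7–I bond is installed, while iodonium ions on the isolated alkenes have no internal nucleophile and revert.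

**Step 10**
Reactants: 14 the silyl-protected iodobutenolide
Product: 15 (5R)-5-[(1E,5E)-8-hydroxy-2,6-dimethylocta-1,5-dien-1-yl]-4-iodo-3-{[(4-methoxybenzyl)oxy]methyl}furan-2(5H)-one
Conditions: HF·pyridine, pyridine, THF, 0 °C → rt
Reagents that add atoms: none
Why: Buffered fluoride desilylation frees the primary alcohol; the benzylic ether, the iodoalkene and the base-sensitive C6–H are not affected.

**Step 11**
Reactants: 15 the primary alcohol
Product: 16 (3E,7E)-8-[(2R)-3-iodo-4-{[(4-methoxybenzyl)oxy]methyl}-5-oxo-2,5-dihydrofuran-2-yl]-3,7-dimethylocta-3,7-dienal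
Conditions: Dess–Martin periodinane, NaHCO3, CH2Cl2, 0 °C; used at once
Reagents that add atoms: none
Why: Dess–Martin oxidation under buffered, near-neutral conditions should give the β,γ-unsaturated aldehyde without moving the alkene into conjugation or epimerising C6.

**Step 12**
Reactants: 16 the iodobutenolide aldehyde
Product: 18 (6R,8S)-8-hydroxy-13-[(4-methoxybenzyl)oxy]germacra-1(10)E,4E,7(11)-trien-12,6-olide, via alkenylchromium dichloride 17 (not isolated)
Conditions: CrCl2 (10 equiv), NiCl2 (cat.), 4-tert-butylpyridine, THF/DMF (3:1), rt, syringe-pump addition of 16 to a final 2 mM; aqueous work-up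
Reagents that add atoms: none
Why: Nozaki–Hiyama–Kishi reaction: zerovalent nickel formed from NiCl2 inserts into the activated C7–I bond of the β-iodobutenolide, transmetalation to chromium gives the C7 alkenylchromium 17 (the normally electrophilic β-carbon now a nucleophile), and this adds to the C8 aldehyde. The closest known types are intramolecular alkenyl iodide–aldehyde macrocyclisations of this kind, ten-membered germacrane ring closures of farnesyl-type chains by organochromium addition, and chromium-mediated additions of β-iodoacrylates to aldehydes. The ten-membered carbocycle closes in a 10-exo-trig mode; the two E-trisubstituted alkenes and the planar butenolide lower the entropic cost and high dilution suppresses dimerisation. The new C8 centre is controlled by C6 through the cyclic transition state together with chelation of trivalent chromium by the C13 benzylic ether oxygen (five-membered chelate Cr–C7=C11–C13–O); this holds the aldehyde oxygen in the butenolide plane on the C13 side, C9 on the face of C5 and H8 on the face of H6, so the 6,8-cis alcohol (8S) should form. The step needs addition to win over β-elimination of the C6 lactone oxygen, over reduction of the C–I bond and over enolisation or alkene migration of the aldehyde; the covalent, weakly basic C–Cr bond secures this and tolerates lactone and ether. Translactonisation cannot follow because C8 lies trans to the lactone carbonyl across C7=C11.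

**Step 13**
Reactants: 19 (R)-3-bromo-2-hydroxy-2-methylpropanoic acid
Product: 21 (R)-3-chloro-2-hydroxy-2-methylpropanoic acid, via sodium glycidate 20 (not isolated)
Conditions: 2 M NaOH, H2O, 0 °C; then conc. HCl, 0 °C → rt
Reagents that add atoms: hydrogen chloride, Cl
Why: Intramolecular Williamson closure to the (S)-2-methylglycidate followed by acid-promoted opening by chloride at the unhindered CH2 carbon exchanges bromine for chlorine without touching the quaternary stereocentre.

**Step 14**
Reactants: 21 (R)-3-chloro-2-hydroxy-2-methylpropanoic acid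
Product: 23 (S)-3-chloro-2-methyl-2-[(trimethylsilyl)oxy]propanoyl chloride, via bis(trimethylsilyl) derivative 22 (not isolated)
Conditions: TMSCl, Et3N, CH2Cl2, 0 °C → rt, filter; then (COCl)2, DMF (cat.), CH2Cl2, 0 °C → rt; concentrated and used crude
Reagents that add atoms: chlorotrimethylsilane, C[Si](C)(C)Cl; oxalyl chloride, O=C(Cl)C(=O)Cl
Why: Bis-silylation followed by conversion of the silyl ester into the acid chloride with oxalyl chloride/DMF under neutral conditions gives an activated acid whose tertiary hydroxyl is masked (the descriptor changes to S by priority only).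

**Step 15**
Reactants: 18 the macrocyclic allylic alcohol; 23 (S)-3-chloro-2-methyl-2-[(trimethylsilyl)oxy]propanoyl chloride
Product: 25 (6R,8S)-8-{[(2R)-3-chloro-2-hydroxy-2-methylpropanoyl]oxy}-13-[(4-methoxybenzyl)oxy]germacra-1(10)E,4E,7(11)-trien-12,6-olide, via trimethylsilyl ether 24 (not isolated)
Conditions: pyridine, DMAP (cat.), CH2Cl2, 0 °C → rt; then citric acid, MeOH, 0 °C
Reagents that add atoms: none
Why: DMAP-catalysed acylation forms the ester at the C8 oxygen with retention at C8; the silyl ether prevents self-condensation and closure of the chlorohydrin to an epoxide, and is cleaved by the mild acid work-up.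

**Step 16**
Reactants: 25 the C8 ester with the C13 benzylic ether
Product: 26 (6R,8S)-8-{[(2R)-3-chloro-2-hydroxy-2-methylpropanoyl]oxy}-13-hydroxygermacra-1(10)E,4E,7(11)-trien-12,6-olide
Conditions: DDQ, CH2Cl2/pH 7 buffer (10:1), 0 °C
Reagents that add atoms: none
Why: Oxidative cleavage of the 4-methoxybenzyl ether by DDQ under neutral conditions should free the C13 alcohol without acid that could trigger transannular cyclisation of the diene.

**Step 17**
Reactants: 26 the C13 alcohol
Product: 27 (6R,8S)-13-acetoxy-8-{[(2R)-3-chloro-2-hydroxy-2-methylpropanoyl]oxy}germacra-1(10)E,4E,7(11)-trien-12,6-olide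
Conditions: Ac2O, pyridine, CH2Cl2, 0 °C
Reagents that add atoms: acetic anhydride, CC(=O)OC(C)=O
Why: Acetylation without a strong acyl-transfer catalyst should take the primary allylic alcohol and leave the hindered tertiary alcohol of the side chain free.

**Step 18**
Reactants: 27 the diene acetate
Product: 29 (1R,4R,5R,6S,8S,10R)-13-acetoxy-8-{[(2R)-3-chloro-2-hydroxy-2-methylpropanoyl]oxy}-1,10:4,5-diepoxygermacr-7(11)-en-12,6-olide, via 1,10-monoepoxide 28 (not isolated)
Conditions: mCPBA (2.5 equiv), NaHCO3, CH2Cl2, 0 °C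
Reagents that add atoms: 3-chloroperoxybenzoic acid, OOC(=O)c1cccc(Cl)c1
Why: Prilezhaev epoxidation; the two electron-rich trisubstituted alkenes should react and the electron-poor butenolide alkene should not, and attack on the outer face of each alkene in the crown conformer with both methyl groups on the β side should give the 1β,10α- and 4α,5β-oxiranes (C1, C10, C4, C5 all R), as in peracid epoxidations of costunolide-type dienes.

**Compound list**

1 | geranyl acetate, (2E)-3,7-dimethylocta-2,6-dien-1-yl acetate | CC(C)=CCC/C(C)=C/COC(C)=O | starting material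
2 | (2E,6E)-8-hydroxy-3,7-dimethylocta-2,6-dien-1-yl acetate | OC/C(C)=C/CC/C(C)=C/COC(C)=O | intermediate (not isolated)
3 | (2E,6E)-3,7-dimethyl-8-oxoocta-2,6-dien-1-yl acetate | O=C/C(C)=C/CC/C(C)=C/COC(C)=O | intermediate
4 | (2E,6E)-3,7-dimethylnona-2,6,8-trien-1-yl acetate | C=C/C(C)=C/CC/C(C)=C/COC(C)=O | intermediate
5 | (2E,6E)-9-(9-borabicyclo[3.3.1]nonan-9-yl)-3,7-dimethylnona-2,6-dien-1-yl acetate | CC(=O)OC/C=C(C)/CC/C=C(C)/CCB1C2CCCC1CCC2 | intermediate (not isolated)
6 | (2E,6E)-3,7-dimethylnona-2,6-diene-1,9-diol | OCC/C(C)=C/CC/C(C)=C/CO | intermediate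
7 | (2E,6E)-9-hydroxy-3,7-dimethylnona-2,6-dienal | OCC/C(C)=C/CC/C(C)=C/C=O | intermediate
8 | (2E,6E)-9-[(tert-butyldimethylsilyl)oxy]-3,7-dimethylnona-2,6-dienal | CC(C)(C)[Si](C)(C)OCC/C(C)=C/CC/C(C)=C/C=O | intermediate
9 | 4-methoxybenzyl propargyl ether, 1-methoxy-4-[(prop-2-yn-1-yloxy)methyl]benzene | C#CCOCc1ccc(OC)cc1 | starting material
10 | {3-[(4-methoxybenzyl)oxy]prop-1-yn-1-yl}(methyl)zinc | C[Zn]C#CCOCc1ccc(OC)cc1 | intermediate (not isolated)
11 | (4S,5E,9E)-12-[(tert-butyldimethylsilyl)oxy]-1-[(4-methoxybenzyl)oxy]-6,10-dimethyldodeca-5,9-dien-2-yn-4-ol | CC(C)(C)[Si](C)(C)OCC/C(C)=C/CC/C(C)=C/[C@@H](C#CCOCc1ccc(OC)cc1)O | intermediate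
12 | (4S,5E,9E)-12-[(tert-butyldimethylsilyl)oxy]-1-[(4-methoxybenzyl)oxy]-6,10-dimethyldodeca-5,9-dien-2-yn-4-yl methyl carbonate | CC(C)(C)[Si](C)(C)OCC/C(C)=C/CC/C(C)=C/[C@@H](C#CCOCc1ccc(OC)cc1)OC(=O)OC | intermediate
13 | methyl (Ra,5E,9E)-12-[(tert-butyldimethylsilyl)oxy]-2-{[(4-methoxybenzyl)oxy]methyl}-6,10-dimethyldodeca-2,3,5,9-tetraenoate | COC(=O)C(COCc1ccc(OC)cc1)=[C@]=C([H])/C=C(C)/CC/C=C(C)/CCO[Si](C)(C)C(C)(C)C | intermediate
14 | (5R)-5-[(1E,5E)-8-[(tert-butyldimethylsilyl)oxy]-2,6-dimethylocta-1,5-dien-1-yl]-4-iodo-3-{[(4-methoxybenzyl)oxy]methyl}furan-2(5H)-one | COc1ccc(COCC2=C(I)[C@@H](/C=C(C)/CC/C=C(C)/CCO[Si](C)(C)C(C)(C)C)OC2=O)cc1 | intermediate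
15 | (5R)-5-[(1E,5E)-8-hydroxy-2,6-dimethylocta-1,5-dien-1-yl]-4-iodo-3-{[(4-methoxybenzyl)oxy]methyl}furan-2(5H)-one | COc1ccc(COCC2=C(I)[C@@H](/C=C(C)/CC/C=C(C)/CCO)OC2=O)cc1 | intermediate
16 | (3E,7E)-8-[(2R)-3-iodo-4-{[(4-methoxybenzyl)oxy]methyl}-5-oxo-2,5-dihydrofuran-2-yl]-3,7-dimethylocta-3,7-dienal | COc1ccc(COCC2=C(I)[C@@H](/C=C(C)/CC/C=C(C)/CC=O)OC2=O)cc1 | intermediate
17 | dichloro{(2R)-2-[(1E,5E)-2,6-dimethyl-8-oxoocta-1,5-dien-1-yl]-4-{[(4-methoxybenzyl)oxy]methyl}-5-oxo-2,5-dihydrofuran-3-yl}chromium (trivalent chromium, solvent ligands omitted) | COc1ccc(COCC2=C([Cr](Cl)Cl)[C@@H](/C=C(C)/CC/C=C(C)/CC=O)OC2=O)cc1 | intermediate (not isolated)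
18 | (6R,8S)-8-hydroxy-13-[(4-methoxybenzyl)oxy]germacra-1(10)E,4E,7(11)-trien-12,6-olide (6α-O, 8α-OH) | COc1ccc(COCC2=C3[C@@H](O)C/C(C)=C/CC/C(C)=C/[C@H]3OC2=O)cc1 | intermediate
19 | (R)-3-bromo-2-hydroxy-2-methylpropanoic acid | OC(=O)[C@@](C)(O)CBr | starting material
20 | sodium (S)-2-methyloxirane-2-carboxylate | [Na+].[O-]C(=O)[C@@](C)(O1)C1 | intermediate (not isolated)
21 | (R)-3-chloro-2-hydroxy-2-methylpropanoic acid | OC(=O)[C@@](C)(O)CCl | intermediate
22 | trimethylsilyl (R)-3-chloro-2-methyl-2-[(trimethylsilyl)oxy]propanoate | C[Si](C)(C)OC(=O)[C@@](C)(O[Si](C)(C)C)CCl | intermediate (not isolated)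
23 | (S)-3-chloro-2-methyl-2-[(trimethylsilyl)oxy]propanoyl chloride | ClC(=O)[C@@](C)(O[Si](C)(C)C)CCl | intermediate
24 | (6R,8S)-8-{[(2R)-3-chloro-2-methyl-2-[(trimethylsilyl)oxy]propanoyl]oxy}-13-[(4-methoxybenzyl)oxy]germacra-1(10)E,4E,7(11)-trien-12,6-olide | COc1ccc(COCC2=C3[C@@H](OC(=O)[C@@](C)(O[Si](C)(C)C)CCl)C/C(C)=C/CC/C(C)=C/[C@H]3OC2=O)cc1 | intermediate (not isolated)
25 | (6R,8S)-8-{[(2R)-3-chloro-2-hydroxy-2-methylpropanoyl]oxy}-13-[(4-methoxybenzyl)oxy]germacra-1(10)E,4E,7(11)-trien-12,6-olide | COc1ccc(COCC2=C3[C@@H](OC(=O)[C@@](C)(O)CCl)C/C(C)=C/CC/C(C)=C/[C@H]3OC2=O)cc1 | intermediate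
26 | (6R,8S)-8-{[(2R)-3-chloro-2-hydroxy-2-methylpropanoyl]oxy}-13-hydroxygermacra-1(10)E,4E,7(11)-trien-12,6-olide | OCC1=C2[C@@H](OC(=O)[C@@](C)(O)CCl)C/C(C)=C/CC/C(C)=C/[C@H]2OC1=O | intermediate
27 | (6R,8S)-13-acetoxy-8-{[(2R)-3-chloro-2-hydroxy-2-methylpropanoyl]oxy}germacra-1(10)E,4E,7(11)-trien-12,6-olide | CC(=O)OCC1=C2[C@@H](OC(=O)[C@@](C)(O)CCl)C/C(C)=C/CC/C(C)=C/[C@H]2OC1=O | intermediate
28 | (1R,6R,8S,10R)-13-acetoxy-8-{[(2R)-3-chloro-2-hydroxy-2-methylpropanoyl]oxy}-1,10-epoxygermacra-4E,7(11)-dien-12,6-olide | CC(=O)OCC1=C2[C@@H](OC(=O)[C@@](C)(O)CCl)C[C@@]3(C)O[C@@H]3CC/C(C)=C/[C@H]2OC1=O | intermediate (not isolated)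
29 | (1R,4R,5R,6S,8S,10R)-13-acetoxy-8-{[(2R)-3-chloro-2-hydroxy-2-methylpropanoyl]oxy}-1,10:4,5-diepoxygermacr-7(11)-en-12,6-olide (CNP0255009.1) | CC(=O)OCC1=C2[C@@H](OC(=O)[C@@](C)(O)CCl)C[C@@]3(C)O[C@@H]3CC[C@@]3(C)O[C@@H]3[C@H]2OC1=O | target

**Step count and risks**

Total step count: 18 (main line 16, side-chain acid 2).
Longest linear sequence: 16 steps (steps 1–12 and 15–18, from geranyl acetate).

Step 12 is the most likely to fail. The ring closure may proceed with poor or reversed facial selectivity at the aldehyde if an open, non-chelated transition state competes (H8 rather than O8 in the butenolide plane to relieve allylic 1,3-strain against the C13 substituent). The fallback does not discard the epimer but turns the esterification into an inverting step. It sets out from 16: the ring closure then delivers the C8 epimer, (6R,8R)-8-hydroxy-13-[(4-methoxybenzyl)oxy]germacra-1(10)E,4E,7(11)-trien-12,6-olide F1. A Mitsunobu reaction of F1 with the free hydroxy acid 21 (PPh3, DIAD, toluene, 0 °C; the tertiary hydroxyl of 21 does not compete) displaces the activated C8 oxygen with inversion and returns to the route at 25. Both C8 epimers therefore converge on 25, one through step 15 and one through this inversion.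

Step 8 is the second risk. Ionisation of the doubly activated (allylic and propargylic) carbonate may leak toward an η3-allyl palladium isomer, or the allenylpalladium may racemise by attack of a second zerovalent palladium before CO insertion, eroding regiochemistry and the centre-to-axis transfer. The fallback separates the ionisation from the palladium chemistry and sets out from 11. Mesylation at low temperature (MsCl, Et3N, THF, −78 °C) gives the mesylate, (4S,5E,9E)-12-[(tert-butyldimethylsilyl)oxy]-1-[(4-methoxybenzyl)oxy]-6,10-dimethyldodeca-5,9-dien-2-yn-4-yl methanesulfonate F2. It is treated in the same flask with LiCuBr2, which displaces it in an anti SN2' sense at the alkyne terminus to give the bromoallene, (Ra,5E,9E)-2-bromo-12-[(tert-butyldimethylsilyl)oxy]-1-[(4-methoxybenzyl)oxy]-6,10-dimethyldodeca-2,3,5,9-tetraene F3. Methoxycarbonylation of the C(sp2)–Br bond of F3 (Pd(PPh3)4, CO, MeOH, Et3N) proceeds with retention and has no allylic leaving group to compete; it comes back to the route at 13.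

Step 18 is the third risk. One of the two alkenes may be attacked on the wrong face if a conformer with the methyl groups anti is populated in this 7(11)-unsaturated ring, and the 3-chlorobenzoic acid formed may open the first oxirane transannularly. The fallback replaces substrate control by reagent control and sets out from 27. Epoxidation uses the chiral dioxirane generated from the fructose-derived Shi ketone, in the enantiomer matched to the two peripheral faces (stoichiometric ketone, Oxone (2KHSO5·KHSO4·K2SO4), NaHCO3 buffer near pH 8, MeCN/dimethoxymethane/H2O, 0 °C). These conditions are acid-free and mild enough for the acetate and the chlorohydrin, and the sequence arrives at 29 by way of 28 without any new compound.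

**Further compounds**

F1 | step 12 | (6R,8R)-8-hydroxy-13-[(4-methoxybenzyl)oxy]germacra-1(10)E,4E,7(11)-trien-12,6-olide | COc1ccc(COCC2=C3[C@H](O)C/C(C)=C/CC/C(C)=C/[C@H]3OC2=O)cc1
F2 | step 8 | (4S,5E,9E)-12-[(tert-butyldimethylsilyl)oxy]-1-[(4-methoxybenzyl)oxy]-6,10-dimethyldodeca-5,9-dien-2-yn-4-yl methanesulfonate | CC(C)(C)[Si](C)(C)OCC/C(C)=C/CC/C(C)=C/[C@@H](C#CCOCc1ccc(OC)cc1)OS(C)(=O)=O
F3 | step 8 | (Ra,5E,9E)-2-bromo-12-[(tert-butyldimethylsilyl)oxy]-1-[(4-methoxybenzyl)oxy]-6,10-dimethyldodeca-2,3,5,9-tetraene | BrC(COCc1ccc(OC)cc1)=[C@]=C([H])/C=C(C)/CC/C=C(C)/CCO[Si](C)(C)C(C)(C)C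
F0 | step 18 | none | none
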